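**Retrosynthetic overview**
1. Target ⇒ alcohol 20 (O‑sulfation last) ⇒ C‑1 vinyl compound 18 + penta‑2,4‑dienoic acid (cross‑metathesis builds the dienoic acid).
2. 18 ⇒ ring A ketone 15 (Shapiro/MeI gives the C‑3 methyl and the C‑3/C‑4 alkene) ⇒ cis‑fused enedione 9 (vinyl cuprate at C‑1, convex‑face hydride at C‑7, Pd α‑alkenylation at C‑2).
3. Key disconnection C‑1–C‑8a: ring A is closed onto ring B by 6‑exo cyclisation of a β‑acylvinyl radical onto a 2‑methylcyclohexenone, which sets the cis ring fusion and C‑8.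
4. Radical precursor 8 ⇒ acid 5 (Stille acylation, iododestannylation) ⇒ methyl 4‑oxobutanoate + ethyl vinyl ketone (organocatalytic Michael/aldol sets C‑4a). Ring B is formed first, ring A second.

Assumption: the target is made in the free acid form drawn (hydrogen sulfate and carboxylic acid), released from its salt on acid‑form resin; locants in the explanations follow the target's octahydronaphthalene numbering (C‑1 dienoic acid chain, C‑2 butenyl, C‑3 methyl, C‑7 oxygen, C‑8 methyl).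

**Step 1**
Reactants: 1 methyl 4‑oxobutanoate; 2 pent‑1‑en‑3‑one
Product: 5 2‑[(1R)‑3‑methyl‑4‑oxocyclohex‑2‑en‑1‑yl]acetic acid, via Michael adduct 3 (not isolated), via enone ester 4 (not isolated)
Conditions: (R)‑2‑[diphenyl(trimethylsilyloxy)methyl]pyrrolidine (10 mol%), ethyl 3,4‑dihydroxybenzoate (20 mol%), neat, 4 °C; then LiOH, THF/H2O, 0 °C to rt; cold 1 M HCl to pH 4
Reagents that add atoms: lithium hydroxide [Li+].[OH-] (oxygen of the CO2H group)
Why: Enamine‑catalysed Michael addition (Hayashi–Jørgensen/Gellman type) in which the (R)‑diarylprolinol ether shields one face of the E‑enamine so that the vinyl ketone adds to the Re face and sets C‑4a as R, followed by hydroxide‑mediated intramolecular aldol condensation (Robinson‑type ring closure) and saponification.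

**Step 2**
Reactants: 5 2‑[(1R)‑3‑methyl‑4‑oxocyclohex‑2‑en‑1‑yl]acetic acid
Product: 8 (4R)‑4‑[(3E)‑4‑iodo‑2‑oxobut‑3‑en‑1‑yl]‑2‑methylcyclohex‑2‑en‑1‑one, via acid chloride 6 (not isolated), via stannyl enone 7 (not isolated)
Conditions: (COCl)2, DMF (cat.), CH2Cl2, 0 °C to rt; then (E)‑Bu3SnCH=CHSnBu3 (1.1 equiv), PdCl2(PPh3)2 (3 mol%), toluene, 60 °C; then I2, CH2Cl2, 0 °C
Reagents that add atoms: oxalyl chloride ClC(=O)C(=O)Cl (Cl of 6 only); (E)‑1,2‑bis(tributylstannyl)ethene CCCC[Sn](CCCC)(CCCC)/C=C/[Sn](CCCC)(CCCC)CCCC; iodine II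
Why: Stille acylation of the acid chloride stops after one coupling because the β‑stannyl enone formed is deactivated, and iododestannylation then gives the E‑vinyl iodide with retention, no stereocentre being touched.

**Step 3 (key step)**
Reactants: 8 (4R)‑4‑[(3E)‑4‑iodo‑2‑oxobut‑3‑en‑1‑yl]‑2‑methylcyclohex‑2‑en‑1‑one
Product: 9 (1S,4aR,8aR)‑1‑methyl‑3,4,4a,5‑tetrahydronaphthalene‑2,6(1H,8aH)‑dione
Conditions: Bu3SnH (1.3 equiv, syringe pump over 6 h), AIBN (0.2 equiv), benzene, 80 °C, 5 mM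
Reagents that add atoms: none
Why: Tin hydride‑mediated vinyl radical cyclisation (Stork type), in which the rapidly inverting β‑acylvinyl σ‑radical adds 6‑exo‑trig to the enone β‑carbon (C‑8a) on the only face the short tether from C‑4a can reach, giving the cis ring fusion, and the resulting α‑keto radical at C‑8 takes hydrogen from Bu3SnH on the convex face anti to the new C‑1–C‑8a bond, leaving the methyl group cis to that bond.

**Step 4**
Reactants: 9 (1S,4aR,8aR)‑1‑methyl‑3,4,4a,5‑tetrahydronaphthalene‑2,6(1H,8aH)‑dione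
Product: 11 (1S,2R,4aR,8S,8aR)‑8‑ethenyl‑1‑methyl‑6‑[(trimethylsilyl)oxy]‑1,2,3,4,4a,5,8,8a‑octahydronaphthalen‑2‑ol, via keto silyl enol ether 10 (not isolated)
Conditions: (CH2=CH)2CuMgBr [from CH2=CHMgBr (2.4 equiv) and CuBr·SMe2 (1.2 equiv)], TMSCl (2 equiv), THF, −78 °C; then LiBH(s‑Bu)3 (1.5 equiv), −78 °C; pH 7 buffer
Reagents that add atoms: vinylmagnesium bromide C=C[Mg]Br; chlorotrimethylsilane C[Si](C)(C)Cl
Why: TMSCl‑accelerated cuprate 1,4‑addition places the vinyl group at C‑1 on the convex face of the cis‑fused enone (trans to ring B), the silyl enol ether so formed masks the ring A ketone, and the bulky borohydride (Selectride reduction) then attacks the C‑7 ketone from the equatorial convex side because the axial C‑8a–C‑1 bond blocks axial attack, giving the axial alcohol cis to the C‑8 methyl group.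

**Step 5**
Reactants: 11 (1S,2R,4aR,8S,8aR)‑8‑ethenyl‑1‑methyl‑6‑[(trimethylsilyl)oxy]‑1,2,3,4,4a,5,8,8a‑octahydronaphthalen‑2‑ol; 12 (2E)‑2‑bromobut‑2‑ene
Product: 15 (3S,4S,4aR,5S,6R,8aR)‑3‑[(2E)‑but‑2‑en‑2‑yl]‑4‑ethenyl‑6‑hydroxy‑5‑methyloctahydronaphthalen‑2(1H)‑one, via dilithium enolate 13 (not isolated), via zinc enolate 14 (not isolated)
Conditions: MeLi (2.2 equiv), THF, 0 °C; ZnCl2 (1.2 equiv); 12 (1.5 equiv), Pd2(dba)3 (2.5 mol%), P(t‑Bu)3 (6 mol%), THF, rt to 50 °C; aq NH4Cl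
Reagents that add atoms: methyllithium [Li]C (Li of 13 and 14 only); zinc chloride Cl[Zn]Cl (ZnCl of 14 only)
Why: Cleavage of the silyl enol ether with MeLi gives the enolate regiospecifically, and zerovalent‑palladium‑catalysed α‑alkenylation of its zinc enolate (Buchwald–Hartwig‑type enolate vinylation) joins the butenyl group to C‑2 only, with retention of the E geometry, anti to the adjacent C‑1 vinyl group, the epimerisable α‑centre resting in the trans‑diequatorial arrangement.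

**Step 6**
Reactants: 15 (3S,4S,4aR,5S,6R,8aR)‑3‑[(2E)‑but‑2‑en‑2‑yl]‑4‑ethenyl‑6‑hydroxy‑5‑methyloctahydronaphthalen‑2(1H)‑one
Product: 16 N'‑[(2E,3S,4S,4aR,5S,6R,8aR)‑3‑[(2E)‑but‑2‑en‑2‑yl]‑4‑ethenyl‑6‑hydroxy‑5‑methyloctahydronaphthalen‑2(1H)‑ylidene]‑2,4,6‑tri(propan‑2‑yl)benzenesulfonohydrazide
Conditions: 2,4,6‑(i‑Pr)3C6H2SO2NHNH2 (1.2 equiv), THF, 4 Å MS, rt
Reagents that add atoms: 2,4,6‑tri(propan‑2‑yl)benzenesulfonohydrazide NNS(=O)(=O)c1c(C(C)C)cc(C(C)C)cc1C(C)C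
Why: Hydrazone condensation at the only ketone gives the E isomer with the N–N bond anti to the hindered C‑2, which later directs deprotonation to C‑4, and no stereocentre changes because C‑2 already sits in its preferred trans position.

**Step 7**
Reactants: 16 the trisylhydrazone of step 6
Product: 18 (1S,2R,4aS,7S,8S,8aR)‑7‑[(2E)‑but‑2‑en‑2‑yl]‑8‑ethenyl‑1,6‑dimethyl‑1,2,3,4,4a,7,8,8a‑octahydronaphthalen‑2‑ol, via vinyllithium 17 (not isolated)
Conditions: n‑BuLi (3.5 equiv), TMEDA, THF, −78 to 0 °C; then MeI (4 equiv), −78 to 0 °C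
Reagents that add atoms: iodomethane CI; n‑butyllithium [Li]CCCC (Li of 17 only)
Why: Shapiro reaction, in which syn‑directed deprotonation of the hydrazone at the C‑4 methylene followed by loss of sulfinate and N2 gives the C‑3 vinyllithium with the double bond fixed at C‑3/C‑4, and methylation with MeI then gives the trisubstituted ring alkene while the extra base only holds the alcohol as its alkoxide and C‑2 becomes configurationally fixed.

**Step 8**
Reactants: 18 the diene alcohol of step 7; 19 (2E)‑penta‑2,4‑dienoic acid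
Product: 20 (2E,4E)‑5‑[(1S,2S,4aS,7R,8S,8aR)‑2‑[(2E)‑but‑2‑en‑2‑yl]‑7‑hydroxy‑3,8‑dimethyl‑1,2,4a,5,6,7,8,8a‑octahydronaphthalen‑1‑yl]penta‑2,4‑dienoic acid
Conditions: 19 (4 equiv), second‑generation Hoveyda–Grubbs catalyst (10 mol%), CH2Cl2, 40 °C
Reagents that add atoms: none
Why: Olefin cross‑metathesis in which the ruthenium carbene engages only the monosubstituted vinyl group and the terminal alkene of the dienoic acid (the trisubstituted alkenes and the acid‑conjugated alkene are spectators), the new disubstituted alkene forming as the favoured E isomer to give the 2E,4E acid.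

**Step 9**
Reactants: 20 the hydroxy dienoic acid of step 8
Product: 22 (2E,4E)‑5‑[(1S,2S,4aS,7R,8S,8aR)‑2‑[(2E)‑but‑2‑en‑2‑yl]‑3,8‑dimethyl‑7‑(sulfooxy)‑1,2,4a,5,6,7,8,8a‑octahydronaphthalen‑1‑yl]penta‑2,4‑dienoic acid, via pyridinium sulfate 21 (not isolated)
Conditions: SO3·pyridine (3 equiv), pyridine, 0 °C to rt; aq NaHCO3; Dowex 50W (H+ form), cold
Reagents that add atoms: sulfur trioxide pyridine complex [O-]S(=O)(=O)[n+]1ccccc1
Why: O‑sulfation of the single secondary alcohol with the SO3–pyridine complex, any mixed carboxylic–sulfuric anhydride being hydrolysed in the bicarbonate work‑up and the acid‑form resin releasing the free hydrogen sulfate without touching a stereocentre.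

**Compound list**
1 | methyl 4‑oxobutanoate | COC(=O)CCC=O | starting material
2 | pent‑1‑en‑3‑one (ethyl vinyl ketone) | CCC(=O)C=C | starting material
3 | methyl (3R)‑3‑formyl‑6‑oxooctanoate | COC(=O)C[C@H](C=O)CCC(=O)CC | intermediate
4 | methyl 2‑[(1R)‑3‑methyl‑4‑oxocyclohex‑2‑en‑1‑yl]acetate | COC(=O)C[C@H]1CCC(=O)C(C)=C1 | intermediate
5 | 2‑[(1R)‑3‑methyl‑4‑oxocyclohex‑2‑en‑1‑yl]acetic acid | OC(=O)C[C@H]1CCC(=O)C(C)=C1 | intermediate
6 | 2‑[(1R)‑3‑methyl‑4‑oxocyclohex‑2‑en‑1‑yl]acetyl chloride | ClC(=O)C[C@H]1CCC(=O)C(C)=C1 | intermediate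
7 | (4R)‑2‑methyl‑4‑[(3E)‑2‑oxo‑4‑(tributylstannyl)but‑3‑en‑1‑yl]cyclohex‑2‑en‑1‑one | CCCC[Sn](CCCC)(CCCC)/C=C/C(=O)C[C@H]1CCC(=O)C(C)=C1 | intermediate
8 | (4R)‑4‑[(3E)‑4‑iodo‑2‑oxobut‑3‑en‑1‑yl]‑2‑methylcyclohex‑2‑en‑1‑one | I/C=C/C(=O)C[C@H]1CCC(=O)C(C)=C1 | intermediate
9 | (1S,4aR,8aR)‑1‑methyl‑3,4,4a,5‑tetrahydronaphthalene‑2,6(1H,8aH)‑dione (cis‑fused; H‑1, H‑4a and H‑8a on one face) | O=C1C[C@H]2CCC(=O)[C@@H](C)[C@H]2C=C1 | intermediate
10 | (1S,4aR,8S,8aR)‑8‑ethenyl‑1‑methyl‑6‑[(trimethylsilyl)oxy]‑3,4,4a,5,8,8a‑hexahydronaphthalen‑2(1H)‑one | C1=C(O[Si](C)(C)C)C[C@H]2CCC(=O)[C@@H](C)[C@H]2[C@@H]1C=C | intermediate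
11 | (1S,2R,4aR,8S,8aR)‑8‑ethenyl‑1‑methyl‑6‑[(trimethylsilyl)oxy]‑1,2,3,4,4a,5,8,8a‑octahydronaphthalen‑2‑ol | C1=C(O[Si](C)(C)C)C[C@H]2CC[C@@H](O)[C@@H](C)[C@H]2[C@@H]1C=C | intermediate
12 | (2E)‑2‑bromobut‑2‑ene | C/C=C(\C)Br | starting material
13 | dilithium enolate‑alkoxide of 11 after loss of the silyl group (configuration as in 11) | C1=C(O[Li])C[C@H]2CC[C@@H](O[Li])[C@@H](C)[C@H]2[C@@H]1C=C | intermediate
14 | chlorozinc enolate (lithium alkoxide) corresponding to 13 | C1=C(O[Zn]Cl)C[C@H]2CC[C@@H](O[Li])[C@@H](C)[C@H]2[C@@H]1C=C | intermediate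
15 | (3S,4S,4aR,5S,6R,8aR)‑3‑[(2E)‑but‑2‑en‑2‑yl]‑4‑ethenyl‑6‑hydroxy‑5‑methyloctahydronaphthalen‑2(1H)‑one | C/C=C(\C)[C@H]1C(=O)C[C@H]2CC[C@@H](O)[C@@H](C)[C@H]2[C@@H]1C=C | intermediate
16 | N'‑[(2E,3S,4S,4aR,5S,6R,8aR)‑3‑[(2E)‑but‑2‑en‑2‑yl]‑4‑ethenyl‑6‑hydroxy‑5‑methyloctahydronaphthalen‑2(1H)‑ylidene]‑2,4,6‑tri(propan‑2‑yl)benzenesulfonohydrazide | C/C=C(\C)[C@H]1/C(=N/NS(=O)(=O)c3c(C(C)C)cc(C(C)C)cc3C(C)C)C[C@H]2CC[C@@H](O)[C@@H](C)[C@H]2[C@@H]1C=C | intermediate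
17 | C‑3 vinyllithium, lithium alkoxide (skeleton and configuration of 18, Li in place of the C‑3 methyl) | C/C=C(\C)[C@H]1C([Li])=C[C@H]2CC[C@@H](O[Li])[C@@H](C)[C@H]2[C@@H]1C=C | intermediate
18 | (1S,2R,4aS,7S,8S,8aR)‑7‑[(2E)‑but‑2‑en‑2‑yl]‑8‑ethenyl‑1,6‑dimethyl‑1,2,3,4,4a,7,8,8a‑octahydronaphthalen‑2‑ol | C/C=C(\C)[C@H]1C(C)=C[C@H]2CC[C@@H](O)[C@@H](C)[C@H]2[C@@H]1C=C | intermediate
19 | (2E)‑penta‑2,4‑dienoic acid | C=C/C=C/C(=O)O | starting material
20 | (2E,4E)‑5‑[(1S,2S,4aS,7R,8S,8aR)‑2‑[(2E)‑but‑2‑en‑2‑yl]‑7‑hydroxy‑3,8‑dimethyl‑1,2,4a,5,6,7,8,8a‑octahydronaphthalen‑1‑yl]penta‑2,4‑dienoic acid | C/C=C(\C)[C@H]1C(C)=C[C@H]2CC[C@@H](O)[C@@H](C)[C@H]2[C@@H]1/C=C/C=C/C(=O)O | intermediate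
21 | pyridinium salt of the C‑7 sulfate monoester of 20 | C/C=C(\C)[C@H]1C(C)=C[C@H]2CC[C@@H](OS(=O)(=O)[O-])[C@@H](C)[C@H]2[C@@H]1/C=C/C=C/C(=O)O.c1cc[nH+]cc1 | intermediate
22 | (2E,4E)‑5‑[(1S,2S,4aS,7R,8S,8aR)‑2‑[(2E)‑but‑2‑en‑2‑yl]‑3,8‑dimethyl‑7‑(sulfooxy)‑1,2,4a,5,6,7,8,8a‑octahydronaphthalen‑1‑yl]penta‑2,4‑dienoic acid | C/C=C(\C)[C@H]1C(C)=C[C@H]2CC[C@@H](OS(=O)(=O)O)[C@@H](C)[C@H]2[C@@H]1/C=C/C=C/C(=O)O | target

**Totals**
Total step count: 9. Longest linear sequence: 9 steps (1 to 22); all other inputs are commercial.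

**Three steps most likely to fail**

Step 3 (radical ring closure). The vinyl radical can instead abstract the activated C‑4a hydrogen (1,5‑transfer), be reduced before it cyclises, or give some trans‑fused product.

Step 5 (α‑alkenylation). The hindered zinc enolate may couple slowly with the trisubstituted alkenyl bromide, and Heck‑type reaction at the vinyl group or loss of enolate regiochemistry can compete. The fallback sets out from 9 and comes back at 15, attaching the butenyl group to an sp2 carbon before the conjugate addition. I2/pyridine in CH2Cl2 gives the α‑iodo enone F1. Negishi coupling with (2E)‑but‑2‑en‑2‑ylzinc chloride (from 12, t‑BuLi, ZnCl2; Pd(PPh3)4, THF) gives the 2‑butenyl enone F2. Vinyl cuprate/TMSCl gives the keto silyl dienol ether F3, which LiBH(s‑Bu)3 reduces in the same pot to the hydroxy silyl dienol ether F4. K2CO3/MeOH removes silicon and equilibrates C‑2 to the trans ketone 15; the risk on this detour is isomerisation of the butenyl alkene into conjugation during that equilibration.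

Step 8 (cross‑metathesis). The vinyl group is flanked by two substituted carbons, and the dienoic acid can dimerise or form a sluggish conjugated carbene. The fallback sets out from 18 and comes back at 20, building the chain in two carbonyl steps. Cross‑metathesis with (E)‑but‑2‑enal (second‑generation Hoveyda–Grubbs catalyst, CH2Cl2, 40 °C) gives the enal F5. Horner–Wadsworth–Emmons reaction with trimethyl phosphonoacetate (LiCl, DBU, MeCN) gives the methyl dienoate F6. LiOH in THF/H2O then gives 20.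

**Further compounds**
F1 | step 5 | α‑iodo enone: 9 bearing iodine at the enone α‑carbon (C‑7 of 9), stereocentres unchanged | O=C1C[C@H]2CCC(=O)[C@@H](C)[C@H]2C=C1I
F2 | step 5 | 2‑butenyl enone: 9 bearing an (E)‑but‑2‑en‑2‑yl group at the enone α‑carbon, stereocentres unchanged | O=C1C[C@H]2CCC(=O)[C@@H](C)[C@H]2C=C1/C(C)=C/C
F3 | step 5 | keto silyl dienol ether: 10 bearing an (E)‑but‑2‑en‑2‑yl group on the enol ether carbon C‑7 | C/C=C(\C)C1=C(O[Si](C)(C)C)C[C@H]2CCC(=O)[C@@H](C)[C@H]2[C@@H]1C=C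
F4 | step 5 | hydroxy silyl dienol ether: 11 bearing an (E)‑but‑2‑en‑2‑yl group on the enol ether carbon C‑7 | C/C=C(\C)C1=C(O[Si](C)(C)C)C[C@H]2CC[C@@H](O)[C@@H](C)[C@H]2[C@@H]1C=C
F5 | step 8 | (2E)‑3‑[(1S,2S,4aS,7R,8S,8aR)‑2‑[(2E)‑but‑2‑en‑2‑yl]‑7‑hydroxy‑3,8‑dimethyl‑1,2,4a,5,6,7,8,8a‑octahydronaphthalen‑1‑yl]prop‑2‑enal | C/C=C(\C)[C@H]1C(C)=C[C@H]2CC[C@@H](O)[C@@H](C)[C@H]2[C@@H]1/C=C/C=O
F6 | step 8 | methyl ester of 20 | C/C=C(\C)[C@H]1C(C)=C[C@H]2CC[C@@H](O)[C@@H](C)[C@H]2[C@@H]1/C=C/C=C/C(=O)OC
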